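**Strategy**

The cis-hydroazulene is cut at the bond between the gem-dimethyl carbon of the seven-membered ring and the neighbouring ring-fusion CH it shares with the cyclopentane. Written with a ketone in place of the exocyclic methylene, that CH is the β-carbon of a cyclopentenyl ketone, and the CMe2 carbon a tertiary radical made by hydrogen-atom transfer to an isopropenyl group. One 7-endo radical conjugate addition therefore closes the seven-membered ring, forms the quaternary carbon and sets both ring-fusion centres from a monocyclic silyloxycyclopentenyl ketone. The side chain is then attached by a tertiary-radical Giese coupling to a chiral cyclopentenone, whose oxidative cleavage gives the dioxabicyclic lactone acetal.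

Key step: step 5

**Remarks on the chemistry**

- Naming: hydroazulenes are named as bicyclo[5.3.0]decanes (C1 and C7 ring fusion, C2 the carbonyl or methylidene carbon, C6 the gem-dimethyl carbon, C10 the five-ring carbon next to C1).
- Assumption: the ring-fusion carbon C1 of ketone 10, which is α to the carbonyl, is taken to rest in the cis-fused form (ring carbonyl anti to the C10 silyloxy group) after protonation or brief equilibration.

**Route**

Step 1
Reactants: 1 5-methylhex-5-enoic acid; 2 N,O-dimethylhydroxylamine hydrochloride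
Product: 3 N-methoxy-N,5-dimethylhex-5-enamide
Conditions: CDI, CH2Cl2, rt; then 2, rt
Reagents that add atoms: none
Why: Acyl imidazole formation followed by aminolysis (Weinreb amide synthesis) is a standard amidation that the remote 1,1-disubstituted alkene does not disturb.

Step 2
Reactants: 4 2-bromocyclopent-2-en-1-one
Product: 5 (R)-2-bromocyclopent-2-en-1-ol
Conditions: (S)-Me-CBS oxazaborolidine (10 mol%), BH3·SMe2, THF, −20 °C; MeOH quench
Reagents that add atoms: none
Why: Corey–Bakshi–Shibata reduction, with the bromovinyl group acting as the large substituent, should deliver hydride to one face of the ketone and set the carbinol centre as (R).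

Step 3
Reactants: 5 (R)-2-bromocyclopent-2-en-1-ol
Product: 6 (R)-[(2-bromocyclopent-2-en-1-yl)oxy](tert-butyl)dimethylsilane
Conditions: TBSCl, imidazole, DMF, rt
Reagents that add atoms: tert-butyldimethylsilyl chloride, CC(C)(C)[Si](C)(C)Cl
Why: Standard silylation of a secondary allylic alcohol, which installs the bulky group that later shields one face of the cyclopentene.

Step 4
Reactants: 6 (R)-[(2-bromocyclopent-2-en-1-yl)oxy](tert-butyl)dimethylsilane; 3 N-methoxy-N,5-dimethylhex-5-enamide
Product: 7 1-[(5R)-5-(tert-butyldimethylsilyloxy)cyclopent-1-en-1-yl]-5-methylhex-5-en-1-one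
Conditions: t-BuLi (2.1 equiv), Et2O, −78 °C; then 3, −78 to 0 °C; aqueous work-up
Reagents that add atoms: none
Why: Bromine–lithium exchange gives a 2-lithiocyclopentene that adds once to the Weinreb amide, whose chelated tetrahedral intermediate collapses to the enone only on work-up (Weinreb ketone synthesis), the carbinol centre being untouched.

Step 5
Reactants: 7 1-[(5R)-5-(tert-butyldimethylsilyloxy)cyclopent-1-en-1-yl]-5-methylhex-5-en-1-one
Product: 10 (1R,7R,10R)-10-(tert-butyldimethylsilyloxy)-6,6-dimethylbicyclo[5.3.0]decan-2-one, via tertiary alkyl radical 8 (not isolated), via α-keto radical 9 (not isolated)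
Conditions: Fe(acac)3 (0.3 equiv), PhSiH3 (slow addition), EtOH/ethylene glycol 5:1, 0.01 M, 60 °C
Reagents that add atoms: none
Why: Fe(acac)3 and PhSiH3 form an iron hydride that transfers a hydrogen atom to the CH2 end of the electron-rich isopropenyl group and not to the electron-poor enone, giving tertiary radical 8, which adds to the β-carbon of the cyclopentenyl ketone, and α-keto radical 9 is then reduced and protonated by ethanol. The closest known reaction type is the iron-mediated reductive olefin–enone coupling (MHAT-initiated Giese reaction) run intramolecularly. The seven-membered ring closes in the 7-endo-trig mode, both enone carbons ending inside the new ring. The ring-fusion CH next to CMe2 is set by attack on the cyclopentene face opposite the allylic silyloxy group, and the α-carbon is set by protonation, which leaves it epimerisable so that the cis-fused ketone can be reached by equilibration. The step needs 7-endo and not 6-exo closure, which the polarity match of a nucleophilic radical with the enone β-carbon and the greater hindrance of the α-carbon should secure, and it needs cyclisation to outrun hydrogenation of the radical, which high dilution and slow silane addition should secure.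

Step 6
Reactants: 10 (1R,7R,10R)-10-(tert-butyldimethylsilyloxy)-6,6-dimethylbicyclo[5.3.0]decan-2-one
Product: 11 (1S,7R,10R)-tert-butyl[(6,6-dimethyl-2-methylidenebicyclo[5.3.0]decan-10-yl)oxy]dimethylsilane
Conditions: Zn, CH2Br2, TiCl4, THF/CH2Cl2, 0 °C to rt
Reagents that add atoms: dibromomethane, BrCBr
Why: Lombardo–Takai methylenation is a non-basic methylene transfer that should convert the hindered, epimerisable ketone into the exocyclic alkene without enolisation or loss of the β-silyloxy group.

Step 7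
Reactants: 11 (1S,7R,10R)-tert-butyl[(6,6-dimethyl-2-methylidenebicyclo[5.3.0]decan-10-yl)oxy]dimethylsilane
Product: 12 (1S,7R,10R)-6,6-dimethyl-2-methylidenebicyclo[5.3.0]decan-10-ol
Conditions: Bu4NF, THF, rt to 50 °C
Reagents that add atoms: none
Why: Fluoride-induced desilylation, with no other fluoride-sensitive group in 11.

Step 8
Reactants: 12 (1S,7R,10R)-6,6-dimethyl-2-methylidenebicyclo[5.3.0]decan-10-ol
Product: 13 (1S,7R)-6,6-dimethyl-2-methylidenebicyclo[5.3.0]decan-10-one
Conditions: Dess–Martin periodinane, NaHCO3, CH2Cl2, 0 °C; used crude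
Reagents that add atoms: none
Why: Dess–Martin oxidation under buffered, non-enolising conditions should give the β,γ-unsaturated ketone without moving the exocyclic double bond into conjugation.

Step 9
Reactants: 13 (1S,7R)-6,6-dimethyl-2-methylidenebicyclo[5.3.0]decan-10-one
Product: 15 methyl (1S,7R,10S)-6,6,10-trimethyl-2-methylidenebicyclo[5.3.0]decan-10-yl oxalate, via lithium alkoxide 14 (not isolated)
Conditions: MeLi, CeCl3, THF, −78 °C; then ClCOCO2Me, −78 to 0 °C
Reagents that add atoms: methyllithium, [Li]C; methyl chlorooxoacetate, COC(=O)C(=O)Cl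
Why: The weakly basic methylcerium reagent (organocerium 1,2-addition) should add to the enolisable ketone from the convex face and the tertiary alkoxide is acylated in situ, the configuration of this carbinol carbon being of no consequence because it later becomes a radical.

Step 10
Reactants: 15 methyl (1S,7R,10S)-6,6,10-trimethyl-2-methylidenebicyclo[5.3.0]decan-10-yl oxalate
Product: 16 cesium 2-{[(1S,7R,10S)-6,6,10-trimethyl-2-methylidenebicyclo[5.3.0]decan-10-yl]oxy}-2-oxoacetate
Conditions: CsOH (1.0 equiv, aq), THF, rt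
Reagents that add atoms: cesium hydroxide, [Cs+].[OH-]
Why: Selective saponification of the unhindered methyl ester of the mixed oxalate should give the bench-stable tertiary cesium oxalate.

Step 11
Reactants: 17 (1R,5S)-2-oxabicyclo[3.3.0]oct-6-en-3-one
Product: 19 (1R,4R,5R)-4-hydroxy-2-oxabicyclo[3.3.0]oct-6-en-3-one, via potassium enolate 18 (not isolated)
Conditions: KN(SiMe3)2, THF, −78 °C; then 2-(phenylsulfonyl)-3-phenyloxaziridine, −78 °C; AcOH quench
Reagents that add atoms: 2-(phenylsulfonyl)-3-phenyloxaziridine, O=S(=O)(c1ccccc1)N1OC1c1ccccc1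
Why: Davis oxidation of the enolate should take place on the convex face of the cis-fused bicyclic lactone, placing the new hydroxyl cis to the ring-fusion hydrogens and setting the carbinol centre of the future tetrahydrofuran.

Step 12
Reactants: 19 (1R,4R,5R)-4-hydroxy-2-oxabicyclo[3.3.0]oct-6-en-3-one
Product: 22 methyl (2R)-2-(tert-butyldimethylsilyloxy)-2-[(1S,5R)-5-(tert-butyldimethylsilyloxy)cyclopent-2-en-1-yl]acetate, via potassium carboxylate 20 (not isolated), via diol methyl ester 21 (not isolated)
Conditions: KOH, MeOH/H2O, 0 °C; concentrate; MeI, DMF, rt; then TBSOTf, 2,6-lutidine, CH2Cl2, −78 to 0 °C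
Reagents that add atoms: potassium hydroxide, [K+].[OH-]; iodomethane, CI; tert-butyldimethylsilyl trifluoromethanesulfonate, CC(C)(C)[Si](C)(C)OS(=O)(=O)C(F)(F)F
Why: Saponification opens the lactone irreversibly, SN2 methylation of the carboxylate gives the methyl ester under neutral conditions that should not re-close the lactone, and both secondary hydroxyls are then silylated, with no stereocentre touched.

Step 13
Reactants: 22 methyl (2R)-2-(tert-butyldimethylsilyloxy)-2-[(1S,5R)-5-(tert-butyldimethylsilyloxy)cyclopent-2-en-1-yl]acetate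
Product: 23 methyl (2R)-2-(tert-butyldimethylsilyloxy)-2-[(1S,5S)-5-(tert-butyldimethylsilyloxy)-4-hydroxycyclopent-2-en-1-yl]acetate (C4 epimers)
Conditions: SeO2 (0.5 equiv), t-BuOOH, CH2Cl2, rt
Reagents that add atoms: tert-butyl hydroperoxide, CC(C)(C)OO (its oxygen is passed on through SeO2, O=[Se]=O)
Why: Selenium dioxide allylic oxidation (ene reaction, then 2,3-sigmatropic shift) keeps the double bond in place and should prefer the ring CH2 over the hindered tertiary allylic CH, the configuration of the new carbinol being irrelevant because it is oxidised next.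

Step 14
Reactants: 23 methyl (2R)-2-(tert-butyldimethylsilyloxy)-2-[(1S,5S)-5-(tert-butyldimethylsilyloxy)-4-hydroxycyclopent-2-en-1-yl]acetate
Product: 24 methyl (2R)-2-(tert-butyldimethylsilyloxy)-2-[(1S,5S)-5-(tert-butyldimethylsilyloxy)-4-oxocyclopent-2-en-1-yl]acetate
Conditions: Dess–Martin periodinane, NaHCO3, CH2Cl2, rt
Reagents that add atoms: none
Why: Dess–Martin oxidation of the allylic alcohol gives the cyclopentenone under neutral conditions that should leave the cis α'-silyloxy centre unepimerised.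

Step 15
Reactants: 16 cesium 2-{[(1S,7R,10S)-6,6,10-trimethyl-2-methylidenebicyclo[5.3.0]decan-10-yl]oxy}-2-oxoacetate; 24 methyl (2R)-2-(tert-butyldimethylsilyloxy)-2-[(1S,5S)-5-(tert-butyldimethylsilyloxy)-4-oxocyclopent-2-en-1-yl]acetate
Product: 26 methyl (2R)-2-(tert-butyldimethylsilyloxy)-2-{(1S,2R,5S)-5-(tert-butyldimethylsilyloxy)-4-oxo-2-[(1S,7R,10S)-6,6,10-trimethyl-2-methylidenebicyclo[5.3.0]decan-10-yl]cyclopentyl}acetate, via hydroazulenyl tertiary radical 25 (not isolated)
Conditions: Ir[dF(CF3)ppy]2(dtbbpy)PF6 (1 mol%), H2O (10 equiv), DME/DMF 3:1, blue LEDs, 60 °C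
Reagents that add atoms: none
Why: Photoredox oxidation of the oxalate releases two CO2 and tertiary radical 25, which should add (Giese reaction) to the enone β-carbon from the convex face of the cis-hydroazulene and anti to the adjacent side chain of the cyclopentenone, setting the quaternary carbon and the neighbouring CH before the α-keto radical is reduced and protonated.

Step 16
Reactants: 26 methyl (2R)-2-(tert-butyldimethylsilyloxy)-2-{(1S,2R,5S)-5-(tert-butyldimethylsilyloxy)-4-oxo-2-[(1S,7R,10S)-6,6,10-trimethyl-2-methylidenebicyclo[5.3.0]decan-10-yl]cyclopentyl}acetate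
Product: 28 the 3-hydroxy derivative of 26 (hydroxyl on the ring CH2 between the ketone and the hydroazulenyl-bearing carbon; either epimer), via potassium enolate 27 (not isolated)
Conditions: KN(SiMe3)2, THF, −78 °C; then 2-(phenylsulfonyl)-3-phenyloxaziridine, −78 °C; AcOH quench
Reagents that add atoms: 2-(phenylsulfonyl)-3-phenyloxaziridine, O=S(=O)(c1ccccc1)N1OC1c1ccccc1
Why: Kinetic deprotonation should occur at the CH2 flank of the ketone and not at the hindered silyloxy-bearing CH, and Davis oxidation of that enolate gives the α-hydroxy ketone, whose new carbinol configuration is lost in the next step.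

Step 17
Reactants: 28 the 3-hydroxy derivative of 26
Product: 29 (2S,3S,4R)-2,4-bis(tert-butyldimethylsilyloxy)-5-methoxy-5-oxo-3-{(1R)-2-oxo-1-[(1S,7R,10R)-6,6,10-trimethyl-2-methylidenebicyclo[5.3.0]decan-10-yl]ethyl}pentanoic acid
Conditions: NaIO4, THF/H2O, rt
Reagents that add atoms: sodium periodate, [Na+].[O-][I](=O)(=O)=O
Why: Periodate cleavage of the α-hydroxy ketone breaks the ring between carbinol and carbonyl carbon, giving the aldehyde from the former and the carboxylic acid from the latter, with the isolated alkene untouched.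

Step 18
Reactants: 29 (2S,3S,4R)-2,4-bis(tert-butyldimethylsilyloxy)-5-methoxy-5-oxo-3-{(1R)-2-oxo-1-[(1S,7R,10R)-6,6,10-trimethyl-2-methylidenebicyclo[5.3.0]decan-10-yl]ethyl}pentanoic acid
Product: 31 methyl (1S,4S,5R,6R,8R)-4-acetoxy-3-oxo-8-[(1S,7R,10R)-6,6,10-trimethyl-2-methylidenebicyclo[5.3.0]decan-10-yl]-2,7-dioxabicyclo[3.2.1]octane-6-carboxylate, via hydroxy lactone acetal 30 (not isolated)
Conditions: HF·pyridine, MeCN, 0 °C to rt; Me3SiOMe quench, concentrate; then Ac2O, pyridine, DMAP, CH2Cl2, 0 °C
Reagents that add atoms: acetic anhydride, CC(=O)OC(C)=O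
Why: Acidic fluoride removes both silyl groups, the freed ester-bearing hydroxyl adds to the aldehyde and the lactol is acylated by the neighbouring acid (lactol formation and acetal acylation), which can only give the bridged lactone acetal with both arms cis on the tetrahydrofuran, and the remaining α-hydroxyl is then acetylated.

**Compound list**

1 | 5-methylhex-5-enoic acid | C=C(C)CCCC(=O)O | starting material
2 | N,O-dimethylhydroxylamine hydrochloride | CNOC.Cl | starting material
3 | N-methoxy-N,5-dimethylhex-5-enamide | C=C(C)CCCC(=O)N(C)OC | intermediate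
4 | 2-bromocyclopent-2-en-1-one | O=C1CCC=C1Br | starting material
5 | (R)-2-bromocyclopent-2-en-1-ol | O[C@@H]1CCC=C1Br | intermediate
6 | (R)-[(2-bromocyclopent-2-en-1-yl)oxy](tert-butyl)dimethylsilane | CC(C)(C)[Si](C)(C)O[C@@H]1CCC=C1Br | intermediate
7 | 1-[(5R)-5-(tert-butyldimethylsilyloxy)cyclopent-1-en-1-yl]-5-methylhex-5-en-1-one | C=C(C)CCCC(=O)C1=CCC[C@H]1O[Si](C)(C)C(C)(C)C | intermediate
8 | tertiary alkyl radical, 6-[(5R)-5-(tert-butyldimethylsilyloxy)cyclopent-1-en-1-yl]-2-methyl-6-oxohexan-2-yl | C[C](C)CCCC(=O)C1=CCC[C@H]1O[Si](C)(C)C(C)(C)C | intermediate (not isolated)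
9 | α-keto radical, (7R,10R)-10-(tert-butyldimethylsilyloxy)-6,6-dimethyl-2-oxobicyclo[5.3.0]decan-1-yl | O=C1CCCC(C)(C)[C@@H]2CC[C@@H](O[Si](C)(C)C(C)(C)C)[C]12 | intermediate (not isolated)
10 | (1R,7R,10R)-10-(tert-butyldimethylsilyloxy)-6,6-dimethylbicyclo[5.3.0]decan-2-one (cis-fused; silyloxy cis to both ring-fusion hydrogens) | O=C1CCCC(C)(C)[C@@H]2CC[C@@H](O[Si](C)(C)C(C)(C)C)[C@H]12 | intermediate
11 | (1S,7R,10R)-tert-butyl[(6,6-dimethyl-2-methylidenebicyclo[5.3.0]decan-10-yl)oxy]dimethylsilane | C=C1CCCC(C)(C)[C@@H]2CC[C@@H](O[Si](C)(C)C(C)(C)C)[C@H]12 | intermediate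
12 | (1S,7R,10R)-6,6-dimethyl-2-methylidenebicyclo[5.3.0]decan-10-ol | C=C1CCCC(C)(C)[C@@H]2CC[C@@H](O)[C@H]12 | intermediate
13 | (1S,7R)-6,6-dimethyl-2-methylidenebicyclo[5.3.0]decan-10-one | C=C1CCCC(C)(C)[C@@H]2CCC(=O)[C@H]12 | intermediate
14 | lithium (1S,7R,10S)-6,6,10-trimethyl-2-methylidenebicyclo[5.3.0]decan-10-olate | C=C1CCCC(C)(C)[C@@H]2CC[C@](C)([O-])[C@H]12.[Li+] | intermediate (not isolated)
15 | methyl (1S,7R,10S)-6,6,10-trimethyl-2-methylidenebicyclo[5.3.0]decan-10-yl oxalate | C=C1CCCC(C)(C)[C@@H]2CC[C@](C)(OC(=O)C(=O)OC)[C@H]12 | intermediate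
16 | cesium 2-{[(1S,7R,10S)-6,6,10-trimethyl-2-methylidenebicyclo[5.3.0]decan-10-yl]oxy}-2-oxoacetate | C=C1CCCC(C)(C)[C@@H]2CC[C@](C)(OC(=O)C(=O)[O-])[C@H]12.[Cs+] | intermediate
17 | (1R,5S)-2-oxabicyclo[3.3.0]oct-6-en-3-one, i.e. (3aS,6aR)-3,3a,6,6a-tetrahydro-2H-cyclopenta[b]furan-2-one | O=C1O[C@@H]2CC=C[C@@H]2C1 | starting material
18 | potassium enolate of 17 | [O-]C1=C[C@H]2C=CC[C@H]2O1.[K+] | intermediate (not isolated)
19 | (1R,4R,5R)-4-hydroxy-2-oxabicyclo[3.3.0]oct-6-en-3-one (hydroxyl on the convex face) | O=C1O[C@@H]2CC=C[C@@H]2[C@H]1O | intermediate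
20 | potassium (2R)-2-hydroxy-2-[(1S,5R)-5-hydroxycyclopent-2-en-1-yl]acetate | C1C=C[C@H]([C@@H](O)C(=O)[O-])[C@@H]1O.[K+] | intermediate (not isolated)
21 | methyl (2R)-2-hydroxy-2-[(1S,5R)-5-hydroxycyclopent-2-en-1-yl]acetate | C1C=C[C@H]([C@@H](O)C(=O)OC)[C@@H]1O | intermediate (not isolated)
22 | methyl (2R)-2-(tert-butyldimethylsilyloxy)-2-[(1S,5R)-5-(tert-butyldimethylsilyloxy)cyclopent-2-en-1-yl]acetate (ring substituents cis) | C1C=C[C@H]([C@@H](O[Si](C)(C)C(C)(C)C)C(=O)OC)[C@@H]1O[Si](C)(C)C(C)(C)C | intermediate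
23 | methyl (2R)-2-(tert-butyldimethylsilyloxy)-2-[(1S,5S)-5-(tert-butyldimethylsilyloxy)-4-hydroxycyclopent-2-en-1-yl]acetate (C4 epimers) | OC1C=C[C@H]([C@@H](O[Si](C)(C)C(C)(C)C)C(=O)OC)[C@@H]1O[Si](C)(C)C(C)(C)C | intermediate
24 | methyl (2R)-2-(tert-butyldimethylsilyloxy)-2-[(1S,5S)-5-(tert-butyldimethylsilyloxy)-4-oxocyclopent-2-en-1-yl]acetate | O=C1C=C[C@H]([C@@H](O[Si](C)(C)C(C)(C)C)C(=O)OC)[C@@H]1O[Si](C)(C)C(C)(C)C | intermediate
25 | hydroazulenyl tertiary radical, (1S,7R)-6,6,10-trimethyl-2-methylidenebicyclo[5.3.0]decan-10-yl | C=C1CCCC(C)(C)[C@@H]2CC[C](C)[C@H]12 | intermediate (not isolated)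
26 | methyl (2R)-2-(tert-butyldimethylsilyloxy)-2-{(1S,2R,5S)-5-(tert-butyldimethylsilyloxy)-4-oxo-2-[(1S,7R,10S)-6,6,10-trimethyl-2-methylidenebicyclo[5.3.0]decan-10-yl]cyclopentyl}acetate | C=C1CCCC(C)(C)[C@@H]2CC[C@@](C)([C@@H]3CC(=O)[C@@H](O[Si](C)(C)C(C)(C)C)[C@H]3[C@@H](O[Si](C)(C)C(C)(C)C)C(=O)OC)[C@H]12 | intermediate
27 | potassium enolate of 26 (enolised towards the ring CH2) | C=C1CCCC(C)(C)[C@@H]2CC[C@@](C)([C@@H]3C=C([O-])[C@@H](O[Si](C)(C)C(C)(C)C)[C@H]3[C@@H](O[Si](C)(C)C(C)(C)C)C(=O)OC)[C@H]12.[K+] | intermediate (not isolated)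
28 | 3-hydroxy derivative of 26 (α-hydroxy ketone, either epimer at the new carbinol) | C=C1CCCC(C)(C)[C@@H]2CC[C@@](C)([C@@H]3C(O)C(=O)[C@@H](O[Si](C)(C)C(C)(C)C)[C@H]3[C@@H](O[Si](C)(C)C(C)(C)C)C(=O)OC)[C@H]12 | intermediate
29 | (2S,3S,4R)-2,4-bis(tert-butyldimethylsilyloxy)-5-methoxy-5-oxo-3-{(1R)-2-oxo-1-[(1S,7R,10R)-6,6,10-trimethyl-2-methylidenebicyclo[5.3.0]decan-10-yl]ethyl}pentanoic acid | C=C1CCCC(C)(C)[C@@H]2CC[C@@](C)([C@H](C=O)[C@H]([C@@H](O[Si](C)(C)C(C)(C)C)C(=O)OC)[C@H](O[Si](C)(C)C(C)(C)C)C(=O)O)[C@H]12 | intermediate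
30 | methyl (1S,4S,5S,6R,8R)-4-hydroxy-3-oxo-8-[(1S,7R,10R)-6,6,10-trimethyl-2-methylidenebicyclo[5.3.0]decan-10-yl]-2,7-dioxabicyclo[3.2.1]octane-6-carboxylate | C=C1CCCC(C)(C)[C@@H]2CC[C@@](C)([C@@H]3[C@@H]4OC(=O)[C@@H](O)[C@H]3[C@H](C(=O)OC)O4)[C@H]12 | intermediate (not isolated)
31 | methyl (1S,4S,5R,6R,8R)-4-acetoxy-3-oxo-8-[(1S,7R,10R)-6,6,10-trimethyl-2-methylidenebicyclo[5.3.0]decan-10-yl]-2,7-dioxabicyclo[3.2.1]octane-6-carboxylate | C=C1CCCC(C)(C)[C@@H]2CC[C@@](C)([C@@H]3[C@@H]4OC(=O)[C@@H](OC(C)=O)[C@H]3[C@H](C(=O)OC)O4)[C@H]12 | target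

**Step count and risks**

Total: 18 steps. Longest linear sequence: 13 steps (steps 2–10, then 15–18, from 2-bromocyclopent-2-en-1-one 4).

Steps most likely to fail:

Step 5 (ring closure). The tertiary radical may be hydrogenated before it closes the seven-membered ring. The iron enolate formed after closure may expel the β-silyloxy group. Facial control by the allylic silyloxy group may be incomplete. The fallback separates radical formation from the hydride medium. It sets out from 7: Mukaiyama hydration (Co(acac)2, PhSiH3, O2, i-PrOH) should trap the same radical with oxygen and give 1-[(5R)-5-(tert-butyldimethylsilyloxy)cyclopent-1-en-1-yl]-5-hydroxy-5-methylhexan-1-one F1. Acylation with ClCOCO2Me (Et3N, DMAP) gives the methyl oxalate F2, and one equivalent of CsOH gives the cesium oxalate F3. Irradiation of F3 with Ir[dF(CF3)ppy]2(dtbbpy)PF6 in wet DME/DMF should release the tertiary radical with no hydride donor present, so the 7-endo addition has no reductive competitor. The fallback comes back to the route at 10.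

Step 15 (fragment coupling). Capture of the hindered tertiary radical by the β-substituted, γ-branched enone may be too slow, so that the radical is lost by reduction or disproportionation. The fallback changes the acceptor and the way the α-oxygen is introduced. It sets out from 24: PhICl2 and pyridine should give the α-chloro enone methyl (2R)-2-(tert-butyldimethylsilyloxy)-2-[(1S,5S)-5-(tert-butyldimethylsilyloxy)-3-chloro-4-oxocyclopent-2-en-1-yl]acetate F4, a more electrophilic radical trap. Coupling of F4 with 16 under the photoredox conditions gives the α-chloro ketone adduct F5. Zinc and Me3SiCl convert F5 regiospecifically into the trimethylsilyl enol ether F6. Rubottom oxidation of F6 with dimethyldioxirane at −78 °C and hydrolytic work-up gives the α-hydroxy ketone, so the fallback comes back to the route at 28.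

Step 18 (final cascade). The free acid may lactonise onto the ester-bearing carbinol instead of acylating the lactol, and the acidic fluoride medium may add HF to, or isomerise, the exocyclic double bond. The fallback closes the lactone by carboxyl activation instead of acid catalysis. It sets out from 29: Bu4NF buffered with AcOH (THF, 0 °C) removes both silyl groups under near-neutral conditions and should give the dihydroxy lactol acid F7, in which the ester-bearing hydroxyl has already closed onto the aldehyde. Yamaguchi activation (2,4,6-trichlorobenzoyl chloride, Et3N, then DMAP, high dilution) then acylates the anomeric hydroxyl. The fallback comes back to the route at 30, which is acetylated as in the second stage of step 18.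

Further compounds

F1 | step 5 | 1-[(5R)-5-(tert-butyldimethylsilyloxy)cyclopent-1-en-1-yl]-5-hydroxy-5-methylhexan-1-one | CC(C)(O)CCCC(=O)C1=CCC[C@H]1O[Si](C)(C)C(C)(C)C
F2 | step 5 | methyl 6-[(5R)-5-(tert-butyldimethylsilyloxy)cyclopent-1-en-1-yl]-2-methyl-6-oxohexan-2-yl oxalate | COC(=O)C(=O)OC(C)(C)CCCC(=O)C1=CCC[C@H]1O[Si](C)(C)C(C)(C)C
F3 | step 5 | cesium 2-({6-[(5R)-5-(tert-butyldimethylsilyloxy)cyclopent-1-en-1-yl]-2-methyl-6-oxohexan-2-yl}oxy)-2-oxoacetate | [Cs+].[O-]C(=O)C(=O)OC(C)(C)CCCC(=O)C1=CCC[C@H]1O[Si](C)(C)C(C)(C)C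
F4 | step 15 | methyl (2R)-2-(tert-butyldimethylsilyloxy)-2-[(1S,5S)-5-(tert-butyldimethylsilyloxy)-3-chloro-4-oxocyclopent-2-en-1-yl]acetate | O=C1C(Cl)=C[C@H]([C@@H](O[Si](C)(C)C(C)(C)C)C(=O)OC)[C@@H]1O[Si](C)(C)C(C)(C)C
F5 | step 15 | 3-chloro derivative of 26 (α-chloro ketone adduct, either epimer at the chlorine-bearing carbon) | C=C1CCCC(C)(C)[C@@H]2CC[C@@](C)([C@@H]3C(Cl)C(=O)[C@@H](O[Si](C)(C)C(C)(C)C)[C@H]3[C@@H](O[Si](C)(C)C(C)(C)C)C(=O)OC)[C@H]12
F6 | step 15 | trimethylsilyl enol ether of 26 (enol ether towards the former CH2) | C=C1CCCC(C)(C)[C@@H]2CC[C@@](C)([C@@H]3C=C(O[Si](C)(C)C)[C@@H](O[Si](C)(C)C(C)(C)C)[C@H]3[C@@H](O[Si](C)(C)C(C)(C)C)C(=O)OC)[C@H]12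
F7 | step 18 | (2S)-2-hydroxy-2-{(2R,3S,4R)-5-hydroxy-2-(methoxycarbonyl)-4-[(1S,7R,10R)-6,6,10-trimethyl-2-methylidenebicyclo[5.3.0]decan-10-yl]oxolan-3-yl}acetic acid (lactol, both anomers) | C=C1CCCC(C)(C)[C@@H]2CC[C@@](C)([C@@H]3C(O)O[C@@H](C(=O)OC)[C@@H]3[C@H](O)C(=O)O)[C@H]12
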